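**Plan**
- Retrosynthetic cuts, in order: the three aryl O–Si bonds; then C2–C3, beside the acetoxy carbon, giving a racemic C3–C7 1-bromoalkyl acetate and a C1–C2 arylethylzinc bromide; then C3–Br and the O–acetyl bond, back to an (E)-5-arylpent-4-enal and acetyl bromide; then C4–C5 (Claisen) and C6–C7 (vinyl addition), back to 4-hydroxybenzaldehyde.
- Forward: no ring is formed at any stage. Starting at C7, vinyl addition makes C6–C7, the Johnson–Claisen rearrangement makes C4–C5 and brings in C3 and C4, acetyl bromide activates C3, nickel joins the C1–C2 arm at C2–C3, and desilylation ends the route.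
- Enabling feature: C3 already carries the acetate oxygen, so a radical at C3 is oxygen-stabilised and has three unlike substituents (OAc, H, the C4 chain). Ring A (catechol on C1) and ring B (phenol on C7) are spectators.
- Stereochemistry: the E C6=C7 alkene comes from the chair Claisen transition state. The only stereocentre, C3 (R), comes from the chiral bis(oxazoline) nickel catalyst in the enantioconvergent coupling.

Key step: step 9

Assumptions (remarks on the chemistry):
- The heptane chain is numbered from the catechol-bearing carbon (C1) to the 4-hydroxyphenyl-bearing carbon (C7); the acetoxy carbon is C3 and is R.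
- The sense of induction of the nickel/bis(oxazoline) catalyst for this substrate pair cannot be predicted with certainty. The route is written with the ligand antipode that delivers 3R, to be fixed in the first run by Mosher ester analysis of a small deacetylated sample.

**Route**

Step 1
Reactants: 1 4-hydroxybenzaldehyde
Product: 2 4-(tert-butyldimethylsilyloxy)benzaldehyde
Conditions: TBSCl (1.1 equiv), imidazole (2 equiv), CH2Cl2, 0 °C → r.t.
Reagents that add atoms: tert-butyldimethylsilyl chloride, CC(C)(C)[Si](C)(C)Cl
Why: Imidazole-promoted silyl ether formation at the acidic phenol; the aldehyde is inert under these conditions.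

Step 2
Reactants: 2 4-(tert-butyldimethylsilyloxy)benzaldehyde; 3 vinylmagnesium bromide
Product: 4 rac-1-[4-(tert-butyldimethylsilyloxy)phenyl]prop-2-en-1-ol
Conditions: CH2=CHMgBr (1.2 equiv), THF, −78 → 0 °C; then sat. aq. NH4Cl
Reagents that add atoms: none
Why: Grignard 1,2-addition to the aryl aldehyde at low temperature should leave the aryl silyl ether intact; the racemic carbinol centre is destroyed in the next step.

Step 3
Reactants: 4 rac-1-[4-(tert-butyldimethylsilyloxy)phenyl]prop-2-en-1-ol; 5 triethyl orthoacetate
Product: 8 ethyl (E)-5-[4-(tert-butyldimethylsilyloxy)phenyl]pent-4-enoate, via mixed orthoester 6 (not isolated), via ketene acetal 7 (not isolated)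
Conditions: MeC(OEt)3 (5 equiv), EtCO2H (5 mol %), 135–140 °C, ethanol distilled off
Reagents that add atoms: none
Why: Johnson–Claisen rearrangement; acid-catalysed exchange and loss of ethanol give the ketene acetal, whose chair [3,3] shift with the aryl group equatorial should deliver the conjugated E C6=C7 alkene and form the C4–C5 bond, bringing in C3 and C4.

Step 4
Reactants: 8 ethyl (E)-5-[4-(tert-butyldimethylsilyloxy)phenyl]pent-4-enoate
Product: 10 (E)-5-[4-(tert-butyldimethylsilyloxy)phenyl]pent-4-enal, via aluminium hemiacetal 9 (not isolated)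
Conditions: iBu2AlH (1.05 equiv), CH2Cl2, −78 °C; MeOH at −78 °C, then aq. potassium sodium tartrate
Reagents that add atoms: none
Why: Partial ester reduction with iBu2AlH; the tetrahedral aluminium hemiacetal is stable at −78 °C and releases the aldehyde only on work-up.

Step 5
Reactants: 10 (E)-5-[4-(tert-butyldimethylsilyloxy)phenyl]pent-4-enal; 11 acetyl bromide
Product: 12 rac-(E)-1-bromo-5-[4-(tert-butyldimethylsilyloxy)phenyl]pent-4-en-1-yl acetate
Conditions: AcBr (1.05 equiv, freshly distilled, HBr-free), CH2Cl2, −20 → 0 °C, argon; volatiles removed in vacuo, crude product used at once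
Reagents that add atoms: none
Why: Uncatalysed addition of an acyl bromide across an aliphatic aldehyde C=O (1-bromoalkyl ester formation); low temperature and acid-free reagent should spare the styrene and the aryl silyl ether, and the racemic C3 centre does not matter because step 9 is stereoconvergent.

Step 6
Reactants: 13 2-(3,4-dihydroxyphenyl)ethanol (hydroxytyrosol)
Product: 14 4-(2-bromoethyl)benzene-1,2-diol
Conditions: 48% aq. HBr, 100 °C, N2
Reagents that add atoms: hydrogen bromide, Br
Why: Acid-mediated SN2 substitution of the protonated primary alcohol by bromide; the phenolic hydroxyls cannot be displaced.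

Step 7
Reactants: 14 4-(2-bromoethyl)benzene-1,2-diol
Product: 15 4-(2-bromoethyl)-1,2-bis(tert-butyldimethylsilyloxy)benzene
Conditions: TBSCl (2.4 equiv), imidazole (5 equiv), CH2Cl2, 0 °C → r.t.
Reagents that add atoms: tert-butyldimethylsilyl chloride, CC(C)(C)[Si](C)(C)Cl
Why: Imidazole-promoted silyl ether formation at both phenols is much faster than N-alkylation of imidazole by the primary bromide at this temperature.

Step 8
Reactants: 15 4-(2-bromoethyl)-1,2-bis(tert-butyldimethylsilyloxy)benzene
Product: 16 2-[3,4-bis(tert-butyldimethylsilyloxy)phenyl]ethylzinc bromide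
Conditions: Zn dust (1.5 equiv), I2 (5 mol %), DMA, 70 °C; supernatant titrated with I2 and used as a solution
Reagents that add atoms: zinc, [Zn]
Why: Direct oxidative insertion of iodine-activated zinc into a primary C–Br bond in a polar amide solvent (alkylzinc halide formation), which aryl silyl ethers tolerate.

Step 9
Reactants: 12 rac-(E)-1-bromo-5-[4-(tert-butyldimethylsilyloxy)phenyl]pent-4-en-1-yl acetate; 16 2-[3,4-bis(tert-butyldimethylsilyloxy)phenyl]ethylzinc bromide
Product: 17 (3R,6E)-1-[3,4-bis(tert-butyldimethylsilyloxy)phenyl]-7-[4-(tert-butyldimethylsilyloxy)phenyl]hept-6-en-3-yl acetate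
Conditions: NiBr2(MeOCH2CH2OMe) (10 mol %), 2,2′-(propane-2,2-diyl)bis(4-phenyl-4,5-dihydrooxazole) as the single antipode that gives 3R (12 mol %), 16 (1.5 equiv), THF/DMA, −10 °C
Reagents that add atoms: none
Why: Proposed new method: an enantioconvergent nickel-catalysed Negishi-type C(sp3)–C(sp3) coupling in which a monovalent nickel bromide complex of the bis(oxazoline) abstracts bromine from either enantiomer of 12 to give the same planar, oxygen-stabilised C3 radical, while transmetalation of 16 onto divalent nickel gives the chiral alkylnickel bromide that captures this radical; reductive elimination from the resulting trivalent dialkylnickel forms C2–C3 and returns monovalent nickel. The closest known reactions are the nickel/bis(oxazoline) enantioconvergent alkylations of racemic 1-bromoalkyl carboxylates by alkylnickel species generated from olefins and hydrosilanes, and the enantioconvergent Negishi alkylations of other alpha-heteroatom-substituted alkyl halides with primary alkylzinc halides; this step joins the electrophile of the first to the nucleophile of the second. No ring is closed, since the bond is made intermolecularly between two open chains. The new C3 stereocentre is controlled only by the chiral ligand on nickel during radical capture and reductive elimination; the ligand has to tell apart acetoxy (which can bind nickel through its carbonyl oxygen), hydrogen and the C4 chain, and never has to compare the two similar arylalkyl arms. The step needs chemoselectivity for the C–Br bond over the C6=C7 styrene and the aryl silyl ethers: no nickel hydride is present, attack of the C3 radical on C6 or C7 would require a four-membered exo or five-membered endo closure, and the 1,2-disubstituted styrene is a poor intermolecular acceptor compared with capture by nickel. It also needs bond formation at the primary carbon of 16 without beta-hydride elimination and chain walking to the benzylic position, which fast radical capture and reductive elimination at low temperature, with no hydride source present, should secure.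

Step 10
Reactants: 17 (3R,6E)-1-[3,4-bis(tert-butyldimethylsilyloxy)phenyl]-7-[4-(tert-butyldimethylsilyloxy)phenyl]hept-6-en-3-yl acetate
Product: 18 (3R,6E)-1-(3,4-dihydroxyphenyl)-7-(4-hydroxyphenyl)hept-6-en-3-yl acetate (CID49831947)
Conditions: KHF2 (7 equiv), MeOH, r.t., argon
Reagents that add atoms: none
Why: Bifluoride desilylation of aryl silyl ethers (phenoxide is a good leaving group on silicon) should be much faster than any attack on the alkyl acetate; the mildly acidic medium protects the catechol from autoxidation and C3 is not involved.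

**Compound list**

1 | 4-hydroxybenzaldehyde | O=Cc1ccc(O)cc1 | starting material
2 | 4-(tert-butyldimethylsilyloxy)benzaldehyde | O=Cc1ccc(O[Si](C)(C)C(C)(C)C)cc1 | intermediate
3 | vinylmagnesium bromide | C=C[Mg]Br | starting material
4 | rac-1-[4-(tert-butyldimethylsilyloxy)phenyl]prop-2-en-1-ol | C=CC(O)c1ccc(O[Si](C)(C)C(C)(C)C)cc1 | intermediate
5 | triethyl orthoacetate | CCOC(C)(OCC)OCC | starting material
6 | rac-1-[4-(tert-butyldimethylsilyloxy)phenyl]prop-2-en-1-yl diethyl orthoacetate (mixed orthoester) | C=CC(OC(C)(OCC)OCC)c1ccc(O[Si](C)(C)C(C)(C)C)cc1 | intermediate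
7 | rac-ketene ethyl 1-[4-(tert-butyldimethylsilyloxy)phenyl]prop-2-en-1-yl acetal | C=CC(OC(=C)OCC)c1ccc(O[Si](C)(C)C(C)(C)C)cc1 | intermediate
8 | ethyl (E)-5-[4-(tert-butyldimethylsilyloxy)phenyl]pent-4-enoate | CCOC(=O)CC/C=C/c1ccc(O[Si](C)(C)C(C)(C)C)cc1 | intermediate
9 | diisobutylaluminium hemiacetal of 8 (O-aluminated 1-ethoxy-5-arylpent-4-en-1-ol, racemic) | CCOC(CC/C=C/c1ccc(O[Si](C)(C)C(C)(C)C)cc1)O[Al](CC(C)C)CC(C)C | intermediate
10 | (E)-5-[4-(tert-butyldimethylsilyloxy)phenyl]pent-4-enal | O=CCC/C=C/c1ccc(O[Si](C)(C)C(C)(C)C)cc1 | intermediate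
11 | acetyl bromide | CC(=O)Br | starting material
12 | rac-(E)-1-bromo-5-[4-(tert-butyldimethylsilyloxy)phenyl]pent-4-en-1-yl acetate | CC(=O)OC(Br)CC/C=C/c1ccc(O[Si](C)(C)C(C)(C)C)cc1 | intermediate
13 | 2-(3,4-dihydroxyphenyl)ethanol (hydroxytyrosol) | OCCc1ccc(O)c(O)c1 | starting material
14 | 4-(2-bromoethyl)benzene-1,2-diol | BrCCc1ccc(O)c(O)c1 | intermediate
15 | 4-(2-bromoethyl)-1,2-bis(tert-butyldimethylsilyloxy)benzene | BrCCc1ccc(O[Si](C)(C)C(C)(C)C)c(O[Si](C)(C)C(C)(C)C)c1 | intermediate
16 | 2-[3,4-bis(tert-butyldimethylsilyloxy)phenyl]ethylzinc bromide | Br[Zn]CCc1ccc(O[Si](C)(C)C(C)(C)C)c(O[Si](C)(C)C(C)(C)C)c1 | intermediate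
17 | (3R,6E)-1-[3,4-bis(tert-butyldimethylsilyloxy)phenyl]-7-[4-(tert-butyldimethylsilyloxy)phenyl]hept-6-en-3-yl acetate | CC(=O)O[C@H](CC/C=C/c1ccc(O[Si](C)(C)C(C)(C)C)cc1)CCc1ccc(O[Si](C)(C)C(C)(C)C)c(O[Si](C)(C)C(C)(C)C)c1 | intermediate
18 | (3R,6E)-1-(3,4-dihydroxyphenyl)-7-(4-hydroxyphenyl)hept-6-en-3-yl acetate | CC(=O)O[C@H](CC/C=C/c1ccc(O)cc1)CCc1ccc(O)c(O)c1 | target

**Step count**
Total: 10 steps. Longest linear sequence: 7 steps (steps 1, 2, 3, 4, 5, 9, 10, from 4-hydroxybenzaldehyde); the zinc branch (steps 6–8) joins at step 9.

**Steps most likely to fail**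

1. Step 9. Enantioselectivity may be eroded by an uncatalysed, zinc-halide-promoted ionisation of the bromoacetate and racemic alkylation by the organozinc. The arylethylnickel species may also isomerise by beta-hydride elimination, and the bromoacetate may lose HBr to an enol acetate before it is consumed.
Fallback (known chemistry): it sets out from bromide 15 and aldehyde 10 and comes back at 17. Bromide 15 would be converted with Mg turnings in Et2O into 2-[3,4-bis(tert-butyldimethylsilyloxy)phenyl]ethylmagnesium bromide F1. Treatment of F1 with ZnCl2 (0.5 equiv), followed by 1,4-dioxane to precipitate the magnesium halides, would then give salt-free bis{2-[3,4-bis(tert-butyldimethylsilyloxy)phenyl]ethyl}zinc F2. Titanium-mediated enantioselective dialkylzinc addition of F2 to aldehyde 10 (Ti(OiPr)4, catalytic trans-1,2-bis(trifluoromethanesulfonamido)cyclohexane of the antipode that leads to 3R, toluene, −20 °C) should give (3R,6E)-1-[3,4-bis(tert-butyldimethylsilyloxy)phenyl]-7-[4-(tert-butyldimethylsilyloxy)phenyl]hept-6-en-3-ol F3. Acetylation of F3 (Ac2O, pyridine, cat. DMAP) returns to 17. The same C2–C3 bond is made, but by polar carbonyl addition, and the acetate is installed afterwards.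

2. Step 5. Traces of HBr may hydrobrominate or oligomerise the electron-rich styrene or loosen the aryl silyl ether, and the moisture-sensitive bromoacetate may hydrolyse during handling.
Fallback: it sets out from acetyl bromide 11, zinc reagent 16 and aldehyde 2 and comes back at 17; the styrene is installed only after the acid-sensitive stage. Commercial pent-4-enal F4 would be treated with 11 under the step 5 conditions; since F4 carries neither a styrene nor a silyl ether, this should give rac-1-bromopent-4-en-1-yl acetate F5 cleanly. Coupling of F5 with 16 under the step 9 conditions should give (3R)-1-[3,4-bis(tert-butyldimethylsilyloxy)phenyl]hept-6-en-3-yl acetate F6. Wittig methylenation of 2 (Ph3PCH3Br, KOtBu, THF) would give tert-butyldimethyl(4-vinylphenoxy)silane F7. Olefin cross-metathesis of F6 with excess F7 (second-generation Grubbs catalyst, CH2Cl2, 40 °C) should give the E alkene 17.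

3. Step 4. The partial reduction may run on to the primary alcohol if the aluminium hemiacetal collapses before the quench, or stop short and leave ester.
Fallback: it sets out from ester 8 and comes back at aldehyde 10. Full reduction (LiAlH4, THF, 0 °C) would give (E)-5-[4-(tert-butyldimethylsilyloxy)phenyl]pent-4-en-1-ol F8. Oxidation of F8 with Dess–Martin periodinane (NaHCO3, CH2Cl2, r.t.) then gives 10, trading one delicate step for two robust ones.

**Further compounds**

F1 | step 9 | 2-[3,4-bis(tert-butyldimethylsilyloxy)phenyl]ethylmagnesium bromide | Br[Mg]CCc1ccc(O[Si](C)(C)C(C)(C)C)c(O[Si](C)(C)C(C)(C)C)c1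
F2 | step 9 | bis{2-[3,4-bis(tert-butyldimethylsilyloxy)phenyl]ethyl}zinc | CC(C)(C)[Si](C)(C)Oc1ccc(CC[Zn]CCc2ccc(O[Si](C)(C)C(C)(C)C)c(O[Si](C)(C)C(C)(C)C)c2)cc1O[Si](C)(C)C(C)(C)C
F3 | step 9 | (3R,6E)-1-[3,4-bis(tert-butyldimethylsilyloxy)phenyl]-7-[4-(tert-butyldimethylsilyloxy)phenyl]hept-6-en-3-ol | O[C@H](CC/C=C/c1ccc(O[Si](C)(C)C(C)(C)C)cc1)CCc1ccc(O[Si](C)(C)C(C)(C)C)c(O[Si](C)(C)C(C)(C)C)c1
F4 | step 5 | pent-4-enal | C=CCCC=O
F5 | step 5 | rac-1-bromopent-4-en-1-yl acetate | CC(=O)OC(Br)CCC=C
F6 | step 5 | (3R)-1-[3,4-bis(tert-butyldimethylsilyloxy)phenyl]hept-6-en-3-yl acetate | CC(=O)O[C@H](CCC=C)CCc1ccc(O[Si](C)(C)C(C)(C)C)c(O[Si](C)(C)C(C)(C)C)c1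
F7 | step 5 | tert-butyldimethyl(4-vinylphenoxy)silane | C=Cc1ccc(O[Si](C)(C)C(C)(C)C)cc1
F8 | step 4 | (E)-5-[4-(tert-butyldimethylsilyloxy)phenyl]pent-4-en-1-ol | OCCC/C=C/c1ccc(O[Si](C)(C)C(C)(C)C)cc1
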